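**Assumption:** the target SMILES has no stereocentres and no stereogenic double bond, so the compound is achiral and "single enantiomer" means the compound as drawn. Nothing stereochemical needs to be set.

## Retrosynthetic overview

1. Target 17 comes from O-methylation and global desilylation of the 5-hydroxy-6-prenyl isoflav-3-ene 14.
2. The C6 prenyl comes from an aromatic Claisen rearrangement of a 5-O-(1,1-dimethylallyl) ether. C6 is the only free ortho position, so the step is regiospecific. The ether is carried as a thermally latent 1,1-dimethylpropargyl ether.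
3. The pyran ring (O1–C2 and C3=C4) is formed in one step by a new oxa-Michael/intramolecular Wittig annulation of salicylaldehyde 5 with the α-aryl vinylphosphonium salt 11.
4. Aldehyde 5 comes from 2,4,6-trihydroxybenzaldehyde; salt 11 comes from 2,4-dihydroxyacetophenone via its enol triflate.
5. Ring order: the A and B rings are purchased; the heterocyclic C ring is the only ring formed (step 6).

## Route

**Step 1**
Reactants: 1 (2,4,6-trihydroxybenzaldehyde); 2 (triisopropylsilyl chloride)
Product: 3 (2,6-dihydroxy-4-(triisopropylsilyloxy)benzaldehyde)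
Conditions: TIPSCl (1.05 equiv), imidazole, DMF, 0 °C to rt
Reagents that add atoms: triisopropylsilyl chloride, CC(C)[Si](Cl)(C(C)C)C(C)C
Why: Selective silylation of the 4-OH, which is the most acidic, unhindered and not hydrogen-bonded to the aldehyde; the bulky TIPS group avoids the two chelated ortho hydroxyls.

**Step 2**
Reactants: 3; 4 (3-chloro-3-methylbut-1-yne)
Product: 5 (2-hydroxy-6-[(2-methylbut-3-yn-2-yl)oxy]-4-(triisopropylsilyloxy)benzaldehyde)
Conditions: 4 (1.3 equiv), DBU, CuCl2·2H2O (1 mol%), MeCN, 0 °C to rt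
Reagents that add atoms: 3-chloro-3-methylbut-1-yne, C#CC(C)(C)Cl
Why: Copper-catalysed propargylic etherification of a phenol; after one of the two equivalent ortho hydroxyls is etherified the other is locked in the hydrogen bond to the aldehyde, so the reaction stops at the mono-ether.

**Step 3**
Reactants: 6 (2,4-dihydroxyacetophenone); 2 (triisopropylsilyl chloride)
Product: 7 (1-[2,4-bis(triisopropylsilyloxy)phenyl]ethanone)
Conditions: TIPSCl (2.4 equiv), imidazole, DMAP (cat.), DMF, 60 °C
Reagents that add atoms: triisopropylsilyl chloride, CC(C)[Si](Cl)(C(C)C)C(C)C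
Why: Exhaustive phenol silylation; heating and DMAP overcome the chelated ortho hydroxyl, and TIPS is chosen because it is base-stable and resists O-to-O migration in the next step.

**Step 4**
Reactants: 7; 8 (N-phenylbis(trifluoromethanesulfonimide))
Product: 9 (1-[2,4-bis(triisopropylsilyloxy)phenyl]vinyl trifluoromethanesulfonate)
Conditions: KHMDS, THF, −78 °C; then PhNTf2, −78 to 0 °C; filter through Et3N-deactivated silica
Reagents that add atoms: N-phenylbis(trifluoromethanesulfonimide), O=S(=O)(N(c1ccccc1)S(=O)(=O)C(F)(F)F)C(F)(F)F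
Why: Kinetic enolisation of the methyl ketone and O-triflation of the enolate gives the 1-aryl vinyl triflate.

**Step 5**
Reactants: 9; 10 (triphenylphosphine)
Product: 11 ({1-[2,4-bis(triisopropylsilyloxy)phenyl]vinyl}triphenylphosphonium trifluoromethanesulfonate)
Conditions: PPh3 (1.0 equiv), Pd(PPh3)4 (3 mol%), THF, 65 °C; precipitate from Et2O/hexane
Reagents that add atoms: triphenylphosphine, c1ccc(cc1)P(c1ccccc1)c1ccccc1
Why: Pd-catalysed C–P coupling of a vinyl triflate with PPh3 (oxidative addition, then C–P reductive elimination) is an established route to vinylphosphonium triflates.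

**Step 6 (key step)**
Reactants: 5; 11
Product: 12 (3-[2,4-bis(triisopropylsilyloxy)phenyl]-5-[(2-methylbut-3-yn-2-yl)oxy]-7-(triisopropylsilyloxy)-2H-chromene)
Conditions: 5, NaH (1.05 equiv), THF, 0 °C; then 11 (1.15 equiv), THF, 0 to 65 °C, Ar
Reagents that add atoms: none (all product atoms come from 5 and 11; Ph3P=O and NaOTf are lost)
Why: Proposed new method: an isoflavene-forming oxa-Michael/intramolecular Wittig annulation in which the sodium phenoxide of 5 adds to the CH2 terminus of the α-aryl vinylphosphonium 11 to form O1–C2 and a semi-stabilised benzylic ylide at C3, which closes on the ortho aldehyde to form C3=C4 with loss of Ph3P=O. The closest known reaction is the Schweizer 2H-chromene synthesis from salicylaldehydes and vinyltriphenylphosphonium bromide; to my knowledge it has not been shown with α-aryl vinylphosphonium salts, for isoflav-3-enes, or on so electron-rich and di-ortho-substituted an aldehyde.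

**Step 7**
Reactants: 12
Product: 13 (3-[2,4-bis(triisopropylsilyloxy)phenyl]-5-[(2-methylbut-3-en-2-yl)oxy]-7-(triisopropylsilyloxy)-2H-chromene)
Conditions: H2 (1 atm), Lindlar catalyst, quinoline, EtOAc, rt, stop at 1 equiv H2
Reagents that add atoms: none (H2 only)
Why: Lindlar semi-hydrogenation reduces the terminal alkyne to the alkene and leaves the conjugated trisubstituted C3=C4 alkene and the aryl silyl ethers untouched.

**Step 8**
Reactants: 13
Product: 14 (3-[2,4-bis(triisopropylsilyloxy)phenyl]-6-(3-methylbut-2-en-1-yl)-7-(triisopropylsilyloxy)-2H-chromen-5-ol)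
Conditions: degassed toluene, 110 °C, sealed tube (trace BHT)
Reagents that add atoms: none
Why: Aromatic Claisen [3,3] rearrangement of the 1,1-dimethylallyl aryl ether delivers a normal prenyl group to C6, the only unsubstituted ortho position (C4a is blocked), and tautomerisation gives the 5-phenol.

**Step 9**
Reactants: 14; 15 (iodomethane)
Product: 16 (3-[2,4-bis(triisopropylsilyloxy)phenyl]-5-methoxy-6-(3-methylbut-2-en-1-yl)-7-(triisopropylsilyloxy)-2H-chromene)
Conditions: MeI, K2CO3, acetone, 50 °C
Reagents that add atoms: iodomethane, CI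
Why: Williamson O-methylation of the only free phenol, which is not chelated; aryl TIPS ethers tolerate anhydrous K2CO3/acetone.

**Step 10**
Reactants: 16
Product: 17 (dehydroglyasperin C; 3-(2,4-dihydroxyphenyl)-5-methoxy-6-(3-methylbut-2-en-1-yl)-2H-chromen-7-ol)
Conditions: TBAF (3.6 equiv), AcOH (3.6 equiv), degassed THF, 0 °C to rt; pH 6 buffer work-up
Reagents that add atoms: none
Why: Fluoride cleavage of the three aryl silyl ethers; the AcOH buffer limits phenoxide oxidation, and the absence of strong acid avoids cyclisation of the 7-OH onto the prenyl group or of the 2'-OH onto C4.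

## Compound list

1 | 2,4,6-trihydroxybenzaldehyde | O=Cc1c(O)cc(O)cc1O | starting material
2 | triisopropylsilyl chloride | CC(C)[Si](Cl)(C(C)C)C(C)C | starting material
3 | 2,6-dihydroxy-4-(triisopropylsilyloxy)benzaldehyde | O=Cc1c(O)cc(O[Si](C(C)C)(C(C)C)C(C)C)cc1O | intermediate
4 | 3-chloro-3-methylbut-1-yne | C#CC(C)(C)Cl | starting material
5 | 2-hydroxy-6-[(2-methylbut-3-yn-2-yl)oxy]-4-(triisopropylsilyloxy)benzaldehyde | O=Cc1c(O)cc(O[Si](C(C)C)(C(C)C)C(C)C)cc1OC(C)(C)C#C | intermediate
6 | 2,4-dihydroxyacetophenone | CC(=O)c1ccc(O)cc1O | starting material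
7 | 1-[2,4-bis(triisopropylsilyloxy)phenyl]ethanone | CC(=O)c1ccc(O[Si](C(C)C)(C(C)C)C(C)C)cc1O[Si](C(C)C)(C(C)C)C(C)C | intermediate
8 | N-phenylbis(trifluoromethanesulfonimide) | O=S(=O)(N(c1ccccc1)S(=O)(=O)C(F)(F)F)C(F)(F)F | starting material
9 | 1-[2,4-bis(triisopropylsilyloxy)phenyl]vinyl trifluoromethanesulfonate | C=C(OS(=O)(=O)C(F)(F)F)c1ccc(O[Si](C(C)C)(C(C)C)C(C)C)cc1O[Si](C(C)C)(C(C)C)C(C)C | intermediate
10 | triphenylphosphine | c1ccc(cc1)P(c1ccccc1)c1ccccc1 | starting material
11 | {1-[2,4-bis(triisopropylsilyloxy)phenyl]vinyl}triphenylphosphonium triflate | C=C(c1ccc(O[Si](C(C)C)(C(C)C)C(C)C)cc1O[Si](C(C)C)(C(C)C)C(C)C)[P+](c1ccccc1)(c1ccccc1)c1ccccc1.[O-]S(=O)(=O)C(F)(F)F | intermediate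
12 | 3-[2,4-bis(triisopropylsilyloxy)phenyl]-5-[(2-methylbut-3-yn-2-yl)oxy]-7-(triisopropylsilyloxy)-2H-chromene | C#CC(C)(C)Oc1cc(O[Si](C(C)C)(C(C)C)C(C)C)cc2OCC(c3ccc(O[Si](C(C)C)(C(C)C)C(C)C)cc3O[Si](C(C)C)(C(C)C)C(C)C)=Cc12 | intermediate
13 | 3-[2,4-bis(triisopropylsilyloxy)phenyl]-5-[(2-methylbut-3-en-2-yl)oxy]-7-(triisopropylsilyloxy)-2H-chromene | C=CC(C)(C)Oc1cc(O[Si](C(C)C)(C(C)C)C(C)C)cc2OCC(c3ccc(O[Si](C(C)C)(C(C)C)C(C)C)cc3O[Si](C(C)C)(C(C)C)C(C)C)=Cc12 | intermediate
14 | 3-[2,4-bis(triisopropylsilyloxy)phenyl]-6-(3-methylbut-2-en-1-yl)-7-(triisopropylsilyloxy)-2H-chromen-5-ol | CC(C)=CCc1c(O)c2C=C(c3ccc(O[Si](C(C)C)(C(C)C)C(C)C)cc3O[Si](C(C)C)(C(C)C)C(C)C)COc2cc1O[Si](C(C)C)(C(C)C)C(C)C | intermediate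
15 | iodomethane | CI | starting material
16 | 3-[2,4-bis(triisopropylsilyloxy)phenyl]-5-methoxy-6-(3-methylbut-2-en-1-yl)-7-(triisopropylsilyloxy)-2H-chromene | COc1c(CC=C(C)C)c(O[Si](C(C)C)(C(C)C)C(C)C)cc2OCC(c3ccc(O[Si](C(C)C)(C(C)C)C(C)C)cc3O[Si](C(C)C)(C(C)C)C(C)C)=Cc12 | intermediate
17 | dehydroglyasperin C, 3-(2,4-dihydroxyphenyl)-5-methoxy-6-(3-methylbut-2-en-1-yl)-2H-chromen-7-ol (achiral) | COc1c2c(cc(O)c1CC=C(C)C)OCC(c1ccc(O)cc1O)=C2 | target

## Summary

**Total steps:** 10
**Longest linear sequence:** 8 (steps 3, 4, 5, 6, 7, 8, 9, 10 from 2,4-dihydroxyacetophenone; the aldehyde branch is 7)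

**Three steps most likely to fail**

1. **Step 6 (proposed new annulation).** Risks are a sluggish Wittig closure onto the electron-rich, di-ortho-substituted aldehyde with a hindered α-aryl ylide, and reversible oxa-Michael addition. Fallback (known chemistry, different ring construction): acylate the phenol of 5 with 2,4-bis(triisopropylsilyloxy)phenylacetyl chloride, close by base-mediated intramolecular Knoevenagel condensation to the 3-arylcoumarin, reduce the lactone with DIBAL to the (Z)-allylic alcohol/phenol, and cyclise by Mitsunobu etherification (PPh3/DIAD) to 12.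

2. **Step 5 (vinylphosphonium formation).** The electron-rich, ortho-silyloxy vinyl triflate 9 may hydrolyse or couple slowly. Fallback: eliminate 9 to 2,4-bis(triisopropylsilyloxy)phenylacetylene and make 11 by Pd-catalysed Markovnikov addition of PPh3/MsOH across the alkyne. This replaces C–P coupling of a triflate with alkyne hydrophosphination.

3. **Step 2 (mono-propargylation of the chelated phenol).** Risks are low conversion or C-alkylation of the phloroglucinol-type ring. Fallback: protect one ortho hydroxyl of 3 as a MOM ether, run the annulation, and remove the MOM group with mild acid (no prenyl or free phenol is present at that stage). Then install the 1,1-dimethylallyl ether on the non-chelated chromene 5-OH by Pd(0)-catalysed O-allylation with tert-butyl (2-methylbut-3-en-2-yl) carbonate and continue with the Claisen rearrangement of step 8.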